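**Strategy.** The plan closes the lower pyran ring (ring F) by joining lower C4 to C4a of ring D at the ketone level, and uncovers the labile 4-hydroxyl only in the last step. Ring D carries the upper flavan at C8, so C4a is its only free carbon ortho to the ether oxygen O1; a Friedel–Crafts acylation of the tethered α-hydroxy acid therefore closes ring F at one site and gives a 3-hydroxyflavanone that survives debenzylation and lets the C3 hydroxyl steer the final hydride. The precursor is an open-chain aryl ether: the all-cis upper unit (from (−)-catechin) O-alkylated by an enantiopure cis-glycidic ester.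

Key step: step 11

Labels: upper flavan unit = rings A (fused arene), C (pyran), B (catechol); lower unit = rings D (fused arene), F (pyran), E (catechol). "Lower C2/C3/C4/C4a" are ring F/D atoms, also in the open-chain precursors.
Assumption: (−)-catechin (2S,3R) is taken as purchasable; the sense of induction of the (S,S)-(salen)MnCl catalyst is assigned by analogy with cis-cinnamate esters.

**Step 1**
Reactants: 1 (−)-catechin
Product: 2 5,7,3′,4′-tetra-O-benzyl-(−)-catechin
Conditions: BnBr (4.4 equiv), K2CO3, DMF, 0 °C → rt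
Reagents that add atoms: benzyl bromide, BrCc1ccccc1
Why: Williamson etherification; the four phenols are alkylated under carbonate conditions while the less acidic C3 alcohol stays free, and no stereocentre is touched.

**Step 2**
Reactants: 2 tetra-O-benzyl-(−)-catechin
Product: 3 (2S,3R,4R)-4-(2-ethoxyethoxy)-tetra-O-benzylcatechin
Conditions: DDQ (2 equiv), HOCH2CH2OEt (5 equiv), CH2Cl2, rt
Reagents that add atoms: 2-ethoxyethanol, CCOCCO
Why: DDQ benzylic oxidation (hydride abstraction at C4, assisted by the 5,7-dialkoxy ring A) with capture of the cation by the alcohol trans to the C2 aryl group; this C4 configuration is erased again in step 3.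

**Step 3**
Reactants: 3 C4 ether; 4 3,5-bis(benzyloxy)phenol
Product: 5 upper-unit phenol (2,3-trans-3,4-trans)
Conditions: 4 (4 equiv), TMSOTf (0.5 equiv), CH2Cl2, −78 °C
Reagents that add atoms: none
Why: Lewis-acid Friedel–Crafts arylation of a flavan-4-yl cation (the coupling used for 4→8 procyanidins): phenol 4 attacks through one of its two equivalent carbons ortho to the free OH (less hindered than the carbon between the two benzyloxy groups, and the site taken in acid-mediated cinnamylations of 4) and anti to the C3 hydroxyl, which sets C4 (3,4-trans, 2,4-cis) by substrate control.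

**Step 4**
Reactants: 5 upper-unit phenol
Product: 6 aryl tert-butyldimethylsilyl ether of 5
Conditions: TBSCl, imidazole, DMF, rt
Reagents that add atoms: tert-butyldimethylsilyl chloride, CC(C)(C)[Si](C)(C)Cl
Why: Selective O-silylation of the phenol over the hindered secondary alcohol; the silyl ether masks the phenol during the oxidation–reduction and is the latent aryloxide for step 9.

**Step 5**
Reactants: 6 aryl silyl ether
Product: 7 (2S,4R)-2,4-cis flavan-3-one
Conditions: Dess–Martin periodinane, NaHCO3, CH2Cl2, rt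
Reagents that add atoms: none
Why: Dess–Martin oxidation of the only free alcohol; the 2,4-cis diaryl arrangement is the thermodynamically favoured one, so the two enolisable centres are not at risk.

**Step 6**
Reactants: 7 flavan-3-one
Product: 8 all-cis flavan-3-ol (2S,3S; silyl ether retained)
Conditions: LiBH(s-Bu)3, THF, −78 °C; AcOH quench at −78 °C
Reagents that add atoms: none
Why: Ketone reduction with a bulky hydride (as in catechin-to-epicatechin inversions): hydride adds to the face opposite the two cis aryl groups at C2 and C4, giving the axial 3-hydroxyl cis to both by substrate control; the cold quench prevents silyl migration to the new alkoxide.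

**Step 7**
Reactants: 9 3,4-bis(benzyloxy)benzaldehyde
Product: 10 ethyl (Z)-3-[3,4-bis(benzyloxy)phenyl]prop-2-enoate
Conditions: (2-MeC6H4O)2P(O)CH2CO2Et, NaH, THF, −78 → 0 °C
Reagents that add atoms: ethyl 2-[bis(2-methylphenoxy)phosphoryl]acetate, CCOC(=O)CP(=O)(Oc1ccccc1C)Oc1ccccc1C
Why: Ando variant of the Horner–Wadsworth–Emmons olefination; the diaryl phosphonate gives the (Z)-cinnamate under kinetic control.

**Step 8**
Reactants: 10 (Z)-cinnamate
Product: 11 ethyl (2S,3S)-cis-3-[3,4-bis(benzyloxy)phenyl]oxirane-2-carboxylate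
Conditions: (S,S)-(salen)MnCl (Jacobsen catalyst, 5 mol %), NaOCl (aq., pH 11.3), 4-phenylpyridine N-oxide, CH2Cl2, 0 °C
Reagents that add atoms: sodium hypochlorite NaOCl, [Na+].[O-]Cl
Why: Jacobsen–Katsuki epoxidation of a cis-cinnamate ester: oxygen transfer from the chiral manganese–salen oxo species sets both epoxide carbons by catalyst control; the minor trans-epoxide from radical leakage is removed by chromatography.

**Step 9**
Reactants: 8 all-cis aryl silyl ether; 11 cis-glycidate
Product: 13 threo hydroxy ester (ring D oxygen on the benzylic carbon), via caesium aryloxide 12 (not isolated)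
Conditions: CsF (2 equiv), 11 (1.5 equiv), DMF, rt → 60 °C
Reagents that add atoms: none
Why: Fluoride desilylation frees the aryloxide, which opens the cis-epoxide by SN2 at the benzylic carbon with inversion (the ester-bearing carbon is deactivated), as in phenoxide and thiolate openings of 3-arylglycidates; this translates the epoxide into lower C2 (R) and lower C3 with the threo relationship of a 2,3-cis flavan.

**Step 10**
Reactants: 13 hydroxy ester
Product: 14 (2S,3R)-3-aryloxy-2-hydroxy acid
Conditions: LiOH, THF/H2O, 0 °C; then 1 M HCl to pH 4 at 0 °C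
Reagents that add atoms: lithium hydroxide LiOH, [Li+].[OH-]
Why: Ester saponification; the α-hydroxy carboxylate has no C–H acidic enough to trigger β-elimination of the aryloxide under these conditions.

**Step 11 (key step)**
Reactants: 14 hydroxy acid
Product: 17 octa-O-benzyl 3-hydroxyflavan-4-one dimer, via mixed anhydride 15 (not isolated), via cyclised bis(trifluoroacetate) 16 (not isolated)
Conditions: (CF3CO)2O (5 equiv), CH2Cl2 (0.01 M), 0 °C → rt; then NaHCO3, MeOH/H2O, 0 °C
Reagents that add atoms: none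
Why: Trifluoroacetic anhydride turns the acid into its mixed anhydride and masks the two alcohols as trifluoroacetates (15); C4a of ring D attacks the activated acyl carbon, trifluoroacetate and the ring proton leave (16), and brief bicarbonate methanolysis frees the alcohols. This is an intramolecular Friedel–Crafts acylation, the classical chroman-4-one synthesis from 3-aryloxypropanoic acids. Ring F closes in a 6-exo-trig mode at the acyl carbon, with the C4a–C8a bond of ring D inside the new ring. No stereocentre is created; lower C2 and C3 (2,3-cis, from the epoxide) are carried through, the α-acyloxy ketone being kept cold and exposed to bicarbonate only briefly to avoid enolisation. The step needs site selectivity, which the substrate secures: C4a is the only free carbon ortho to O1 (C8 bears the upper unit), ring D is a 1,3,5-trioxygenated arene far more nucleophilic than rings A, B and E, and only ring D can close a six-membered ring. It also needs the benzylic aryl ether O1–C2 to resist the acid, which the electron-withdrawing acyloxy and acyl groups on the neighbouring carbons should provide.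

**Step 12**
Reactants: 17 octa-O-benzyl ketone
Product: 18 free polyphenolic 3-hydroxyflavan-4-one dimer
Conditions: H2 (1 atm), Pd(OH)2/C, THF/MeOH, rt
Reagents that add atoms: none
Why: Hydrogenolysis of the eight aryl benzyl ethers; the strongly conjugated aryl ketone (as in taxifolin benzyl ethers) and both pyran rings stay intact, whereas a free lower C4 carbinol would itself be hydrogenolysed, which is why C4 is still a ketone here.

**Step 13**
Reactants: 18 free ketone
Product: 19 target compound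
Conditions: Me4NBH(OAc)3 (excess), MeCN/AcOH (4:1), −30 → 0 °C; pH 6 phosphate buffer quench
Reagents that add atoms: none
Why: Hydroxyl-directed (Evans–Saksena) triacetoxyborohydride reduction: the axial lower C3 hydroxyl binds boron and delivers hydride to the same face of the adjacent ketone, so the new lower C4 hydroxyl is trans to it (4S, substrate control), which is also the epimer favoured whenever 2,3-cis flavan-4-ols equilibrate.

**Compound list**
1 | (−)-catechin, (2S,3R)-2-(3,4-dihydroxyphenyl)chroman-3,5,7-triol | Oc1cc(O)c2c(c1)O[C@@H](c1ccc(O)c(O)c1)[C@H](O)C2 | starting material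
2 | 5,7,3′,4′-tetra-O-benzyl-(−)-catechin (2S,3R) | c1ccccc1COc1cc(OCc3ccccc3)c2c(c1)O[C@@H](c1ccc(OCc3ccccc3)c(OCc3ccccc3)c1)[C@H](O)C2 | intermediate
3 | (2S,3R,4R)-4-(2-ethoxyethoxy)-tetra-O-benzylcatechin (ether trans to the C2 aryl, cis to 3-OH) | c1ccccc1COc1cc(OCc3ccccc3)c2c(c1)O[C@@H](c1ccc(OCc3ccccc3)c(OCc3ccccc3)c1)[C@H](O)[C@@H]2OCCOCC | intermediate
4 | 3,5-bis(benzyloxy)phenol | Oc1cc(OCc2ccccc2)cc(OCc2ccccc2)c1 | starting material
5 | (2S,3R,4S)-tetra-O-benzylcatechin bearing at C4 a 2,4-bis(benzyloxy)-6-hydroxyphenyl group (ring D) trans to 3-OH and cis to the C2 aryl | c1ccccc1COc1cc(OCc3ccccc3)c2c(c1)O[C@@H](c1ccc(OCc3ccccc3)c(OCc3ccccc3)c1)[C@H](O)[C@H]2c1c(O)cc(OCc3ccccc3)cc1OCc3ccccc3 | intermediate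
6 | tert-butyldimethylsilyl ether of the ring D phenol of 5 | c1ccccc1COc1cc(OCc3ccccc3)c2c(c1)O[C@@H](c1ccc(OCc3ccccc3)c(OCc3ccccc3)c1)[C@H](O)[C@H]2c1c(O[Si](C)(C)C(C)(C)C)cc(OCc3ccccc3)cc1OCc3ccccc3 | intermediate
7 | (2S,4R)-2,4-cis flavan-3-one (C3 ketone of 6) | c1ccccc1COc1cc(OCc3ccccc3)c2c(c1)O[C@@H](c1ccc(OCc3ccccc3)c(OCc3ccccc3)c1)C(=O)[C@H]2c1c(O[Si](C)(C)C(C)(C)C)cc(OCc3ccccc3)cc1OCc3ccccc3 | intermediate
8 | all-cis flavan-3-ol (2S,3S; 3-OH cis to the C2 aryl and to ring D at C4), ring D phenol as silyl ether | c1ccccc1COc1cc(OCc3ccccc3)c2c(c1)O[C@@H](c1ccc(OCc3ccccc3)c(OCc3ccccc3)c1)[C@@H](O)[C@H]2c1c(O[Si](C)(C)C(C)(C)C)cc(OCc3ccccc3)cc1OCc3ccccc3 | intermediate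
9 | 3,4-bis(benzyloxy)benzaldehyde | O=Cc1ccc(OCc2ccccc2)c(OCc2ccccc2)c1 | starting material
10 | ethyl (Z)-3-[3,4-bis(benzyloxy)phenyl]prop-2-enoate | CCOC(=O)/C=C\c1ccc(OCc2ccccc2)c(OCc2ccccc2)c1 | intermediate
11 | ethyl (2S,3S)-cis-3-[3,4-bis(benzyloxy)phenyl]oxirane-2-carboxylate | CCOC(=O)[C@H]1O[C@H]1c1ccc(OCc2ccccc2)c(OCc2ccccc2)c1 | intermediate
12 | caesium aryloxide of desilylated 8 | c1ccccc1COc1cc(OCc3ccccc3)c2c(c1)O[C@@H](c1ccc(OCc3ccccc3)c(OCc3ccccc3)c1)[C@@H](O)[C@H]2c1c([O-])cc(OCc3ccccc3)cc1OCc3ccccc3.[Cs+] | intermediate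
13 | ring D aryl ether of ethyl (2S,3R)-3-[3,4-bis(benzyloxy)phenyl]-2-hydroxypropanoate, linked through the C3 oxygen (threo); upper unit all-cis | c1ccccc1COc1cc(OCc3ccccc3)c2c(c1)O[C@@H](c1ccc(OCc3ccccc3)c(OCc3ccccc3)c1)[C@@H](O)[C@H]2c1c(O[C@H](c3ccc(OCc4ccccc4)c(OCc4ccccc4)c3)[C@H](O)C(=O)OCC)cc(OCc3ccccc3)cc1OCc3ccccc3 | intermediate
14 | corresponding (2S,3R)-3-aryloxy-2-hydroxypropanoic acid | c1ccccc1COc1cc(OCc3ccccc3)c2c(c1)O[C@@H](c1ccc(OCc3ccccc3)c(OCc3ccccc3)c1)[C@@H](O)[C@H]2c1c(O[C@H](c3ccc(OCc4ccccc4)c(OCc4ccccc4)c3)[C@H](O)C(=O)O)cc(OCc3ccccc3)cc1OCc3ccccc3 | intermediate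
15 | bis(O-trifluoroacetyl) mixed carboxylic–trifluoroacetic anhydride of 14 | c1ccccc1COc1cc(OCc3ccccc3)c2c(c1)O[C@@H](c1ccc(OCc3ccccc3)c(OCc3ccccc3)c1)[C@@H](OC(=O)C(F)(F)F)[C@H]2c1c(O[C@H](c3ccc(OCc4ccccc4)c(OCc4ccccc4)c3)[C@H](OC(=O)C(F)(F)F)C(=O)OC(=O)C(F)(F)F)cc(OCc3ccccc3)cc1OCc3ccccc3 | intermediate
16 | bis(trifluoroacetate) of ketone 17 | c1ccccc1COc1cc(OCc3ccccc3)c2c(c1)O[C@@H](c1ccc(OCc3ccccc3)c(OCc3ccccc3)c1)[C@@H](OC(=O)C(F)(F)F)[C@H]2c1c(OCc3ccccc3)cc(OCc3ccccc3)c2c1O[C@H](c1ccc(OCc3ccccc3)c(OCc3ccccc3)c1)[C@H](OC(=O)C(F)(F)F)C2=O | intermediate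
17 | octa-O-benzyl dimer: upper all-cis flavan-3-ol (2S,3S,4R) linked C4→C8 to lower (2R,3S)-2,3-cis-3-hydroxyflavan-4-one | c1ccccc1COc1cc(OCc3ccccc3)c2c(c1)O[C@@H](c1ccc(OCc3ccccc3)c(OCc3ccccc3)c1)[C@@H](O)[C@H]2c1c(OCc3ccccc3)cc(OCc3ccccc3)c2c1O[C@H](c1ccc(OCc3ccccc3)c(OCc3ccccc3)c1)[C@H](O)C2=O | intermediate
18 | debenzylated ketone: upper (2S,3S,4R) unit linked 4→8 to lower (2R,3S)-3-hydroxyflavan-4-one | Oc1cc(O)c2c(c1)O[C@@H](c1ccc(O)c(O)c1)[C@@H](O)[C@H]2c1c(O)cc(O)c2c1O[C@H](c1ccc(O)c(O)c1)[C@H](O)C2=O | intermediate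
19 | CNP0114173.1: upper (2S,3S,4R) all-cis flavan-3-ol linked 4→8 to lower (2R,3R,4S)-2,3-cis-3,4-trans flavan-3,4-diol | Oc1cc(O)c2c(c1)O[C@@H](c1ccc(O)c(O)c1)[C@@H](O)[C@H]2c1c(O)cc(O)c2c1O[C@H](c1ccc(O)c(O)c1)[C@H](O)[C@H]2O | target

**Step count.** Total: 13 steps. Longest linear sequence: 11 steps (steps 1–6 and 9–13, from (−)-catechin).

**Steps most likely to fail**

Step 9. The bulky ortho-substituted aryloxide may react sluggishly, or the electron-rich benzylic carbon may open with partial ionisation (loss of clean inversion), or attack may occur at the ester-bearing carbon. The fallback uses the stereo-complementary retentive opening and sets out from 9 and 8. Aldehyde 9 is olefinated with (EtO)2P(O)CH2CO2Et/NaH to the (E)-cinnamate F1, which is epoxidised with a Shi-type chiral ketone and KHSO5 to the trans-(2S,3R)-glycidate F2. Silyl ether 8 is desilylated with Bu4NF to the free all-cis phenol F3. Heating neutral F3 with F2 in toluene without base opens the electron-rich trans-epoxide at the benzylic carbon with retention (hydrogen-bonded ion-pair cis-opening, as known for 3-(4-methoxyphenyl)glycidates with arenethiols). This gives the same threo hydroxy ester, and the route is rejoined at 13.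

Step 11. The acid released may cleave the benzylic aryl ether of the open chain, the α-acyloxy ketone may enolise and epimerise, or the electron-rich rings may be C-trifluoroacetylated. The fallback makes the same C4–C4a bond by hydroxyalkylation at low temperature and adjusts the oxidation level afterwards; it sets out from 13. Et3SiOTf/2,6-lutidine gives the bis(triethylsilyl) ether F4, and i-Bu2AlH at −78 °C gives the α-silyloxy aldehyde F5. BF3·OEt2 with 2,6-di-tert-butyl-4-methylpyridine in dilute CH2Cl2 at −78 °C closes ring F by intramolecular Friedel–Crafts hydroxyalkylation to the carbinol F6. Dess–Martin oxidation gives the chroman-4-one bis(silyl ether) F7, and HF·pyridine removes the silyl groups, rejoining the route at 17.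

Step 13. Face selection may be eroded by hydride delivery from the peri 5-hydroxyl or by external hydride, and the acidic medium may ionise the new benzylic carbinol (self-condensation or ionic over-reduction). The fallback separates reduction from stereocontrol and sets out from 18. NaBH4 in EtOH/H2O at 0 °C (basic medium, no ionisation) should give mainly the 3,4-cis carbinol F8 by attack anti to the axial 3-hydroxyl. Brief equilibration of F8 at high dilution in aqueous acetate buffer (pH about 4) epimerises lower C4 through the benzylic cation; water returns trans to the C3 hydroxyl, as in all 4-substituted 2,3-cis flavans, giving 19.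

**Further compounds**
F1 | step 9 | ethyl (E)-3-[3,4-bis(benzyloxy)phenyl]prop-2-enoate | CCOC(=O)/C=C/c1ccc(OCc2ccccc2)c(OCc2ccccc2)c1
F2 | step 9 | ethyl (2S,3R)-trans-3-[3,4-bis(benzyloxy)phenyl]oxirane-2-carboxylate | CCOC(=O)[C@H]1O[C@@H]1c1ccc(OCc2ccccc2)c(OCc2ccccc2)c1
F3 | step 9 | free all-cis phenol (desilylated 8) | c1ccccc1COc1cc(OCc3ccccc3)c2c(c1)O[C@@H](c1ccc(OCc3ccccc3)c(OCc3ccccc3)c1)[C@@H](O)[C@H]2c1c(O)cc(OCc3ccccc3)cc1OCc3ccccc3
F4 | step 11 | bis(triethylsilyl) ether of hydroxy ester 13 | c1ccccc1COc1cc(OCc3ccccc3)c2c(c1)O[C@@H](c1ccc(OCc3ccccc3)c(OCc3ccccc3)c1)[C@@H](O[Si](CC)(CC)CC)[C@H]2c1c(O[C@H](c3ccc(OCc4ccccc4)c(OCc4ccccc4)c3)[C@H](O[Si](CC)(CC)CC)C(=O)OCC)cc(OCc3ccccc3)cc1OCc3ccccc3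
F5 | step 11 | α-triethylsilyloxy aldehyde from F4 | c1ccccc1COc1cc(OCc3ccccc3)c2c(c1)O[C@@H](c1ccc(OCc3ccccc3)c(OCc3ccccc3)c1)[C@@H](O[Si](CC)(CC)CC)[C@H]2c1c(O[C@H](c3ccc(OCc4ccccc4)c(OCc4ccccc4)c3)[C@H](O[Si](CC)(CC)CC)C=O)cc(OCc3ccccc3)cc1OCc3ccccc3
F6 | step 11 | cyclised lower 4-carbinol (3,4-trans expected), both C3 hydroxyls as triethylsilyl ethers | c1ccccc1COc1cc(OCc3ccccc3)c2c(c1)O[C@@H](c1ccc(OCc3ccccc3)c(OCc3ccccc3)c1)[C@@H](O[Si](CC)(CC)CC)[C@H]2c1c(OCc3ccccc3)cc(OCc3ccccc3)c2c1O[C@H](c1ccc(OCc3ccccc3)c(OCc3ccccc3)c1)[C@H](O[Si](CC)(CC)CC)[C@H]2O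
F7 | step 11 | bis(triethylsilyl) ether of ketone 17 | c1ccccc1COc1cc(OCc3ccccc3)c2c(c1)O[C@@H](c1ccc(OCc3ccccc3)c(OCc3ccccc3)c1)[C@@H](O[Si](CC)(CC)CC)[C@H]2c1c(OCc3ccccc3)cc(OCc3ccccc3)c2c1O[C@H](c1ccc(OCc3ccccc3)c(OCc3ccccc3)c1)[C@H](O[Si](CC)(CC)CC)C2=O
F8 | step 13 | lower C4 epimer of 19 (2,3-cis-3,4-cis) | Oc1cc(O)c2c(c1)O[C@@H](c1ccc(O)c(O)c1)[C@@H](O)[C@H]2c1c(O)cc(O)c2c1O[C@H](c1ccc(O)c(O)c1)[C@H](O)[C@@H]2O
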